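(The numbers of this flask stand for no real mixture, and the outcome is calculated.)

Turn every constant into a time at the charged amounts before you let anything run.

all flasks: Z 24 mM; time 3.0 h

| flask | Q |
|---|---|
| Tuesday's | 36.0 mM |
| Friday's | 110 mM |

    Q ⇌ E (K1 = 1.4, k1 = 0.0044 s⁻¹)
    Z + X → Z.X (k2 = 0.015 M⁻¹ s⁻¹)
    Z + Q ⇌ X + J (K3 = 0.040, k3 = 0.12 M⁻¹ s⁻¹)

- which of these there is most of at the end, counted by the Z in it, Tuesday's (Z.X / Z / X)
- which of these there is most of at the end, counted by the Z in it, Friday's (Z.X / Z / X)
- amount of the one of these that there is most of at the end, in percent of the Z charged, Tuesday's
- amount of the one of these that there is most of at the end, in percent of the Z charged, Friday's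

- in percentages every species weighs as the Z in it: one Z.X counts as two
- run time (Tuesday's): 3.0 h

I began with Tuesday's flask and the exchange of Q with E, which relaxed in about 2.21 min and left 15.0 mM of Q free. The step making X and J then had a time of 9.26 min, short against the run, so I took it as balanced (a quasi-equilibrium): X times J stood at 0.040 times Z times free Q. With X equal to J at first, that gave 3.79 mM of X. The step joining Z and X then had a time of 4.88 h, longer than either of the others, so I called it the rate-limiting step.

But every Z.X left a J behind, so J grew and the balance pressed X down. Taking J as Z.X and holding Z, I found that the square of Z.X per Z grew as 2 times the joining constant times the balance constant times free Q times the time. Its root came to 0.441. Each Z.X holds two Z, so, with X left out of the count, I reckoned the Z left as one part in one plus two such ratios, 53.1 % of the charge.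

The link I reforged was free Q, which I had held fixed although each J made used up a Q. That J came to about 5.62 mM, which brought free Q down to 12.7 mM. The ratio became 0.405, and this I named the choke ratio, Z.X held per Z left at the end. By this reckoning Z left came to 55.2 %, with 44.8 % for Z.X and X together, less than Z, so I committed to Z as the largest on Tuesday's.

The forecast said Z at 55 % for Tuesday's and Z.X at 54 % for Friday's, holding that “the slow, irreversible Z + X → Z.X step drains the system”.

The flasks gave Z at 54.8 % on Tuesday's and Z.X at 54.6 % on Friday's. At the end of Tuesday's, the half-life of Z by the forward rate of the step making X and J alone was 0.13 h, shorter than the run of 3.0 h. In my reckoning the choke ratio goes as the root of free Q, so, taking the same share of Q as free as on Tuesday's, Friday's charge of 110 mM turns 0.405 into 0.708, which leaves 41.4 % of Z; Z in Friday's flask stood at 37.8 %.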